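The flask cannot hold more target than its first nucleophile can supply, at one nucleophile per target. I call the ceiling the charge of first nucleophile over the charge of substrate, with first nucleophile as the limiting reagent for target.

- Tuesday's: substrate 0.25 M; first nucleophile 0.062 M; capture agent 0.0125 M; gas 71 mM (held); run made earlier
- flask: substrate 0.25 M; first nucleophile 0.125 M; capture agent 0.0125 M; gas 71 mM (held); time 2.5 min

- Tuesday's (time / s: other capture product / %, target / %): 10.0: 1.7, 21.1; 15.0: 1.7, 24.7; 25.0: 4.8, 27.5; 50.0: 11.7, 26.6

(readings scatter by 1 percentage point)

- the earlier runs were read with a standard deviation of 1 percentage point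
- at the start none of the gas is in solution

- ratio of other capture product to target at 1.2 s
- ratio of other capture product to target at 2.5 min
- which of other capture product and target there is more of at 2.5 min

50.0% is the ceiling in the new flask. The same rule gives Tuesday's run 24.8%, and its target reads 24.7%, 27.5% and 26.6% from 15.0 s on, so I trust it. The new flask has twice Tuesday's first nucleophile, and 50.0% of its substrate lies above the ceiling.

Now I follow the fraction of substrate left. Substrate itself was not read on Tuesday, but the two products at 10.0 s read 22.8% together, so by those readings at most 77.2% of it is left there, and if the fall is first order its constant is at least 0.0259 s⁻¹. With that constant I estimate that the new flask reaches its ceiling at about 26.8 s.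

After its ceiling, Tuesday's other capture product grows by a fraction 0.00276 s⁻¹ of the substrate charged, reckoned between its last two readings. That is my weak link, since those readings are close together and each carries the scatter. Taken from 15.0 s instead, the span is longer and the slope is 0.00286 s⁻¹. Over the time from 26.8 s to 2.5 min this gives 35.2%, less than the room above the ceiling. I commit to a ratio of 0.704 at 2.5 min, with target ahead. At 1.2 s I say only that the ratio is small, because gas starts out of solution.

The forecast gives 0.005 at 1.2 s, 0.55 at 2.5 min, lower than mine, and target ahead, arguing that “little gas is dissolved and the nucleophile is doubled”.

The flask gives 0.00215 and 0.655, with target ahead.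

    substrate → open intermediate (k = 0.0376 s⁻¹)
    first nucleophile + open intermediate → target (k = 10.9 M⁻¹ s⁻¹)
    second nucleophile + open intermediate → other capture product (k = 6.62 M⁻¹ s⁻¹)
    open intermediate → side product (k = 0.00250 s⁻¹)
    open intermediate + capture agent → trapped intermediate (k = 0.0141 M⁻¹ s⁻¹)
    gas ⇌ second nucleophile, rate k6*(csat - [second nucleophile]) (kL = 0.00824 s⁻¹)

Target stands at 50.0% under a ceiling of 50.0%, and the neighbour charged with 0.050 M of first nucleophile, with a ceiling of 20.0%, holds 20.0%. In the flask, second nucleophile is made 1.00 times as fast as it is used up at 0.306 min, and 1.10 times as fast at 2.50 min. The gas transfer from an empty solution amounts to a fraction 0.00234 s⁻¹ of the substrate charged, and other capture product in the flask stands at 32.7% at 2.50 min.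

The data were generated by integration with made-up constants; noise was put on by code.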